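The two halves of the biaryl are constitutional isomers of one lignan monomer. The carbinol carbon and its CH neighbour have the same configuration in both, and the benzylic carbon is bonded either to ring oxygen O1 (oxolane) or to arene carbon C8a (tetralin ring C1–C4/C4a/C8a). The route therefore makes a single enantiopure, all-cis 2-aryl-3-(benzyloxymethyl)-4-(arylmethyl)oxolan-4-ol aryl bromide. A Lewis acid breaks its C2–O1 bond and the guaiacylmethyl ring recloses onto C2, forming the C1–C8a bond, the carbocycle and the C1 stereocentre at once. A second portion of the same bromide is borylated, joined to the tetralin bromide by Suzuki coupling, and debenzylated.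

Key step: step 11

Assumption: the oxolane half is read from the SMILES as (2R,3R,4S), with aryl, hydroxymethyl and arylmethyl groups all on one face; (R)-TRIP is taken to expose the Re face of the aryl aldehyde, as it does with simple allyl- and crotylboronic pinacol esters, and the (S)-acid would be used if the sense were opposite.
Locants used: oxolanes O1, C2 (aryl-bearing), C3, C4 (carbinol), C5; tetralins C1 (aryl-bearing), C2, C3 (carbinol), C4, C4a, C8a.

Step 1
Reactants: 1 5-bromovanillin; 2 benzyl bromide
Product: 3 4-(benzyloxy)-3-bromo-5-methoxybenzaldehyde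
Conditions: K2CO3, DMF, 60 °C
Reagents that add atoms: none
Why: Williamson O-benzylation of the phenoxide should proceed cleanly because the aldehyde and the aryl bromide are inert to K2CO3 and benzyl bromide.

Step 2
Reactants: 4 (benzyloxy)acetaldehyde; 5 ethyl acrylate
Product: 6 ethyl 4-(benzyloxy)-3-hydroxy-2-methylidenebutanoate (racemic)
Conditions: 1,4-diazabicyclo[2.2.2]octane (20 mol%), excess 5 as solvent, rt
Reagents that add atoms: none
Why: Morita–Baylis–Hillman reaction, in which the amine adds to the acrylate and the resulting enolate attacks the activated α-alkoxy aldehyde; the carbinol centre forms as a racemate and is erased in step 4.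

Step 3
Reactants: 6 ethyl 4-(benzyloxy)-3-hydroxy-2-methylidenebutanoate
Product: 7 ethyl 3-(acetyloxy)-4-(benzyloxy)-2-methylidenebutanoate (racemic)
Conditions: Ac2O, pyridine, 4-(dimethylamino)pyridine (5 mol%), 0 °C → rt
Reagents that add atoms: acetic anhydride, CC(=O)OC(C)=O
Why: Nucleophile-catalysed O-acetylation of the secondary allylic alcohol installs the leaving group needed for allylic substitution.

Step 4
Reactants: 7 ethyl 3-(acetyloxy)-4-(benzyloxy)-2-methylidenebutanoate
Product: 8 ethyl (2E)-4-(benzyloxy)-2-[(4,4,5,5-tetramethyl-1,3,2-dioxaborolan-2-yl)methyl]but-2-enoate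
Conditions: bis(pinacolato)diboron (B2pin2), Pd2(dba)3 [tris(dibenzylideneacetone)dipalladium] (2.5 mol%), toluene, 50 °C
Reagents that add atoms: bis(pinacolato)diboron, CC1(C)OB(OC1(C)C)B1OC(C)(C)C(C)(C)O1
Why: Palladium-catalysed allylic borylation of a Morita–Baylis–Hillman acetate, in which zerovalent palladium ionises the acetate to a 2-carboethoxy π-allyl complex and boron is delivered to the unsubstituted terminus, should give the trisubstituted enoate with the benzyloxymethyl group trans to the ester (E), the geometry normally preferred by ester-derived acetates.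

Step 5
Reactants: 3 4-(benzyloxy)-3-bromo-5-methoxybenzaldehyde; 8 ethyl (2E)-4-(benzyloxy)-2-[(4,4,5,5-tetramethyl-1,3,2-dioxaborolan-2-yl)methyl]but-2-enoate
Product: 10 (4R,5R)-5-[4-(benzyloxy)-3-bromo-5-methoxyphenyl]-4-[(benzyloxy)methyl]-3-methylideneoxolan-2-one, via O-boryl hydroxy ester 9 (not isolated)
Conditions: (R)-3,3'-bis(2,4,6-triisopropylphenyl)-1,1'-binaphthyl-2,2'-diyl hydrogen phosphate [(R)-TRIP] (10 mol%), toluene, rt; then TsOH·H2O (10 mol%), rt
Reagents that add atoms: none
Why: Chiral phosphoric acid-catalysed allylboration followed by acid-catalysed lactonisation: the closed chair transition state with the aryl group equatorial and the benzyloxymethyl group (cis to CH2B in 8) axial gives the syn adduct and hence the 4,5-cis lactone, while the (R)-acid, hydrogen-bonded to a boronate oxygen and the formyl hydrogen, exposes the Re face of 3 and so sets both centres as R; the uncatalysed addition of this ester-deactivated boronate is slow at room temperature and should not erode the selectivity.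

Step 6
Reactants: 10 (4R,5R)-5-[4-(benzyloxy)-3-bromo-5-methoxyphenyl]-4-[(benzyloxy)methyl]-3-methylideneoxolan-2-one
Product: 11 (1R,2R)-1-[4-(benzyloxy)-3-bromo-5-methoxyphenyl]-2-[(benzyloxy)methyl]-3-methylidenebutane-1,4-diol
Conditions: i-Bu2AlH (4 equiv), CH2Cl2, −78 → 0 °C; aqueous potassium sodium tartrate
Reagents that add atoms: none
Why: Hydride reduction of the α-methylene lactone by 1,2-addition through the lactol and enal should give the allylic 1,4-diol without touching the aryl bromide, the benzyl ethers or the two stereocentres.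

Step 7
Reactants: 11 (1R,2R)-1-[4-(benzyloxy)-3-bromo-5-methoxyphenyl]-2-[(benzyloxy)methyl]-3-methylidenebutane-1,4-diol
Product: 13 (2R,3R)-2-[4-(benzyloxy)-3-bromo-5-methoxyphenyl]-3-[(benzyloxy)methyl]-4-methylideneoxolane, via primary allylic tosylate 12 (not isolated)
Conditions: NaH (2.5 equiv), THF, 0 °C; then TsCl (1.0 equiv), 0 °C → rt
Reagents that add atoms: none
Why: Chemoselective O-sulfonylation followed by intramolecular Williamson etherification: the unhindered primary allylic alkoxide is tosylated first and is displaced by the benzylic alkoxide (direct or allylic attack gives the same ring), so the benzylic C–O bond is never broken and the 2,3-cis relationship is kept.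

Step 8
Reactants: 13 (2R,3R)-2-[4-(benzyloxy)-3-bromo-5-methoxyphenyl]-3-[(benzyloxy)methyl]-4-methylideneoxolane
Product: 14 (3R,6R,7R)-6-[4-(benzyloxy)-3-bromo-5-methoxyphenyl]-7-[(benzyloxy)methyl]-1,5-dioxaspiro[2.4]heptane
Conditions: 3-chloroperoxybenzoic acid (mCPBA), CH2Cl2/saturated aqueous NaHCO3, 0 °C
Reagents that add atoms: 3-chloroperoxybenzoic acid, OOC(=O)c1cccc(Cl)c1
Why: Prilezhaev epoxidation of the exocyclic 1,1-disubstituted alkene should occur on the face opposite the cis-disposed aryl and benzyloxymethyl groups, which places the epoxide oxygen trans to both and sets the future carbinol centre, while the bicarbonate phase protects the acid-labile benzylic ether.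

Step 9
Reactants: 15 4-bromo-2-methoxyphenol; 2 benzyl bromide
Product: 16 1-(benzyloxy)-4-bromo-2-methoxybenzene
Conditions: K2CO3, DMF, rt
Reagents that add atoms: none
Why: Williamson O-benzylation of the phenoxide masks the acidic hydroxyl before the Grignard reagent is formed.

Step 10
Reactants: 14 (3R,6R,7R)-6-[4-(benzyloxy)-3-bromo-5-methoxyphenyl]-7-[(benzyloxy)methyl]-1,5-dioxaspiro[2.4]heptane; 16 1-(benzyloxy)-4-bromo-2-methoxybenzene
Product: 18 (2R,3R,4S)-2-[4-(benzyloxy)-3-bromo-5-methoxyphenyl]-4-{[4-(benzyloxy)-3-methoxyphenyl]methyl}-3-[(benzyloxy)methyl]oxolan-4-ol, via arylmagnesium bromide 17 (not isolated)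
Conditions: 16, Mg, THF, 40 °C; solution decanted onto CuI (10 mol%), then 14, THF, −30 → 0 °C; aqueous NH4Cl
Reagents that add atoms: none
Why: Copper-catalysed opening of a 2,2-disubstituted epoxide by an aryl Grignard reagent occurs by SN2 attack at the unhindered CH2 terminus, so the C4–O bond and its configuration are untouched, the tertiary alcohol ends trans to the C3 substituent with the new arylmethyl group cis to it, and the aryl bromide of 14 does not exchange with the Grignard reagent at this temperature.

Step 11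
Reactants: 18 (2R,3R,4S)-2-[4-(benzyloxy)-3-bromo-5-methoxyphenyl]-4-{[4-(benzyloxy)-3-methoxyphenyl]methyl}-3-[(benzyloxy)methyl]oxolan-4-ol
Product: 19 (1S,2S,3S)-7-(benzyloxy)-1-[4-(benzyloxy)-3-bromo-5-methoxyphenyl]-2-[(benzyloxy)methyl]-3-(hydroxymethyl)-6-methoxy-1,2,3,4-tetrahydronaphthalen-3-ol
Conditions: BF3·OEt2 (0.5 equiv), CH2Cl2, −40 → 0 °C; saturated aqueous NaHCO3
Reagents that add atoms: none
Why: BF3 coordinates O1 and the oxolane C2–O1 bond ionises to a benzylic cation stabilised by the para-benzyloxy group, while the C5 oxygen leaves the ring as a borate that becomes the primary alcohol on work-up. The closest known reaction is the acid-promoted isomerisation of 2-aryl-4-(arylmethyl)oxolane lignans into 1-aryltetralin cyclolignans, as in the conversion of olivil into cycloolivil. The carbocycle closes by intramolecular Friedel–Crafts alkylation in which the carbon of the guaiacylmethyl ring that is ortho to the CH2 tether and para to OMe attacks the cation (six-membered closure through the ortho carbon, Ar2-6 mode, 6-endo with respect to the arene π bond), and the arenium ion then loses a proton. The new C1 stereocentre is controlled by the adjacent centre that becomes tetralin C2: in the half-chair transition state the aryl and benzyloxymethyl groups are both pseudo-equatorial, which gives the 1,2-trans product, and because the cation is planar any C2 epimer of 18 converges on the same outcome. The step needs regioselectivity for the position para and not ortho to OMe, which the methoxy group secures electronically and the crowding of the alternative site between OMe and the tether secures sterically, and it needs chemoselective ionisation, which follows from C2–O1 being the only C–O bond benzylic to an alkoxy-donor ring. The carbinol carbon and its CH neighbour are not touched and already carry the configuration of tetralin C3 and C2.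

Step 12
Reactants: 18 (2R,3R,4S)-2-[4-(benzyloxy)-3-bromo-5-methoxyphenyl]-4-{[4-(benzyloxy)-3-methoxyphenyl]methyl}-3-[(benzyloxy)methyl]oxolan-4-ol
Product: 20 (2R,3R,4S)-2-[4-(benzyloxy)-3-methoxy-5-(4,4,5,5-tetramethyl-1,3,2-dioxaborolan-2-yl)phenyl]-4-{[4-(benzyloxy)-3-methoxyphenyl]methyl}-3-[(benzyloxy)methyl]oxolan-4-ol
Conditions: bis(pinacolato)diboron (B2pin2), PdCl2(dppf) {[1,1'-bis(diphenylphosphino)ferrocene]dichloropalladium} (5 mol%), KOAc, 1,4-dioxane, 85 °C
Reagents that add atoms: bis(pinacolato)diboron, CC1(C)OB(OC1(C)C)B1OC(C)(C)C(C)(C)O1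
Why: Miyaura borylation by oxidative addition of the aryl bromide to zerovalent palladium, acetate-assisted transmetalation and reductive elimination should give the arylboronic ester, and the weak base and absence of acid leave the tertiary alcohol, the benzylic ether and all stereocentres alone.

Step 13
Reactants: 19 (1S,2S,3S)-7-(benzyloxy)-1-[4-(benzyloxy)-3-bromo-5-methoxyphenyl]-2-[(benzyloxy)methyl]-3-(hydroxymethyl)-6-methoxy-1,2,3,4-tetrahydronaphthalen-3-ol; 20 (2R,3R,4S)-2-[4-(benzyloxy)-3-methoxy-5-(4,4,5,5-tetramethyl-1,3,2-dioxaborolan-2-yl)phenyl]-4-{[4-(benzyloxy)-3-methoxyphenyl]methyl}-3-[(benzyloxy)methyl]oxolan-4-ol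
Product: 21 (2R,3R,4S)-2-{4-(benzyloxy)-3-[2-(benzyloxy)-5-[(1S,2S,3S)-7-(benzyloxy)-2-[(benzyloxy)methyl]-3-hydroxy-3-(hydroxymethyl)-6-methoxy-1,2,3,4-tetrahydronaphthalen-1-yl]-3-methoxyphenyl]-5-methoxyphenyl}-4-{[4-(benzyloxy)-3-methoxyphenyl]methyl}-3-[(benzyloxy)methyl]oxolan-4-ol
Conditions: Pd(OAc)2 (5 mol%), 2-dicyclohexylphosphino-2',6'-dimethoxybiphenyl (SPhos, 10 mol%), K3PO4, toluene/H2O (10:1), 80 °C
Reagents that add atoms: none
Why: Suzuki–Miyaura cross-coupling with a bulky electron-rich biarylphosphine should join the two ortho-benzyloxy partners into the 2,2'-dioxygenated biaryl, whose single ortho substituent on each ring leaves the axis freely rotating, and the free hydroxyl groups and the oxolane are tolerated by the basic medium.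

Step 14
Reactants: 21 hexa-O-benzyl biaryl (name as in step 13)
Product: 22 (2R,3R,4S)-2-{4-hydroxy-3-[2-hydroxy-5-[(1S,2S,3S)-3,7-dihydroxy-2,3-bis(hydroxymethyl)-6-methoxy-1,2,3,4-tetrahydronaphthalen-1-yl]-3-methoxyphenyl]-5-methoxyphenyl}-4-[(4-hydroxy-3-methoxyphenyl)methyl]-3-(hydroxymethyl)oxolan-4-ol (CNP0344108.1)
Conditions: H2 (1 atm), Pd/C (10 wt% palladium on carbon), EtOAc/MeOH (4:1), rt
Reagents that add atoms: none
Why: Catalytic hydrogenolysis should cleave the four aryl and two primary alkyl benzyl ethers to toluene under neutral conditions, while the oxolane C2–O1 bond is expected to survive because no acid is present and its aryl ring is tetrasubstituted and crowded by the all-cis oxolane, and no stereocentre is affected.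

Compound list
1 | 5-bromovanillin (3-bromo-4-hydroxy-5-methoxybenzaldehyde) | COc1cc(C=O)cc(Br)c1O | starting material
2 | benzyl bromide | BrCc1ccccc1 | starting material
3 | 4-(benzyloxy)-3-bromo-5-methoxybenzaldehyde | COc1cc(C=O)cc(Br)c1OCc1ccccc1 | intermediate
4 | (benzyloxy)acetaldehyde | O=CCOCc1ccccc1 | starting material
5 | ethyl acrylate | C=CC(=O)OCC | starting material
6 | ethyl 4-(benzyloxy)-3-hydroxy-2-methylidenebutanoate (racemic) | CCOC(=O)C(=C)C(O)COCc1ccccc1 | intermediate
7 | ethyl 3-(acetyloxy)-4-(benzyloxy)-2-methylidenebutanoate (racemic) | CCOC(=O)C(=C)C(OC(C)=O)COCc1ccccc1 | intermediate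
8 | ethyl (2E)-4-(benzyloxy)-2-[(4,4,5,5-tetramethyl-1,3,2-dioxaborolan-2-yl)methyl]but-2-enoate | CCOC(=O)/C(CB1OC(C)(C)C(C)(C)O1)=C/COCc1ccccc1 | intermediate
9 | ethyl (3R,4R)-4-[4-(benzyloxy)-3-bromo-5-methoxyphenyl]-3-[(benzyloxy)methyl]-2-methylidene-4-[(4,4,5,5-tetramethyl-1,3,2-dioxaborolan-2-yl)oxy]butanoate | CCOC(=O)C(=C)[C@H](COCc1ccccc1)[C@@H](OB1OC(C)(C)C(C)(C)O1)c1cc(OC)c(OCc2ccccc2)c(Br)c1 | intermediate (not isolated)
10 | (4R,5R)-5-[4-(benzyloxy)-3-bromo-5-methoxyphenyl]-4-[(benzyloxy)methyl]-3-methylideneoxolan-2-one (4,5-cis) | C=C1C(=O)O[C@@H](c2cc(OC)c(OCc3ccccc3)c(Br)c2)[C@H]1COCc1ccccc1 | intermediate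
11 | (1R,2R)-1-[4-(benzyloxy)-3-bromo-5-methoxyphenyl]-2-[(benzyloxy)methyl]-3-methylidenebutane-1,4-diol | OCC(=C)[C@H](COCc1ccccc1)[C@@H](O)c1cc(OC)c(OCc2ccccc2)c(Br)c1 | intermediate
12 | (3R,4R)-4-[4-(benzyloxy)-3-bromo-5-methoxyphenyl]-3-[(benzyloxy)methyl]-4-hydroxy-2-methylidenebutyl 4-methylbenzenesulfonate | Cc1ccc(cc1)S(=O)(=O)OCC(=C)[C@H](COCc1ccccc1)[C@@H](O)c1cc(OC)c(OCc2ccccc2)c(Br)c1 | intermediate (not isolated)
13 | (2R,3R)-2-[4-(benzyloxy)-3-bromo-5-methoxyphenyl]-3-[(benzyloxy)methyl]-4-methylideneoxolane (2,3-cis) | C=C1CO[C@@H](c2cc(OC)c(OCc3ccccc3)c(Br)c2)[C@H]1COCc1ccccc1 | intermediate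
14 | (3R,6R,7R)-6-[4-(benzyloxy)-3-bromo-5-methoxyphenyl]-7-[(benzyloxy)methyl]-1,5-dioxaspiro[2.4]heptane (epoxide oxygen trans to the C7 substituent) | C1O[C@@]12CO[C@@H](c3cc(OC)c(OCc4ccccc4)c(Br)c3)[C@H]2COCc1ccccc1 | intermediate
15 | 4-bromo-2-methoxyphenol | COc1cc(Br)ccc1O | starting material
16 | 1-(benzyloxy)-4-bromo-2-methoxybenzene | COc1cc(Br)ccc1OCc1ccccc1 | intermediate
17 | [4-(benzyloxy)-3-methoxyphenyl]magnesium bromide | COc1cc([Mg]Br)ccc1OCc1ccccc1 | intermediate (not isolated)
18 | (2R,3R,4S)-2-[4-(benzyloxy)-3-bromo-5-methoxyphenyl]-4-{[4-(benzyloxy)-3-methoxyphenyl]methyl}-3-[(benzyloxy)methyl]oxolan-4-ol | COc1cc(C[C@@]2(O)CO[C@@H](c3cc(OC)c(OCc4ccccc4)c(Br)c3)[C@H]2COCc2ccccc2)ccc1OCc1ccccc1 | intermediate (key-step precursor)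
19 | (1S,2S,3S)-7-(benzyloxy)-1-[4-(benzyloxy)-3-bromo-5-methoxyphenyl]-2-[(benzyloxy)methyl]-3-(hydroxymethyl)-6-methoxy-1,2,3,4-tetrahydronaphthalen-3-ol | Brc1cc([C@H]2c3cc(OCc4ccccc4)c(OC)cc3C[C@@](O)(CO)[C@@H]2COCc2ccccc2)cc(OC)c1OCc1ccccc1 | intermediate (key-step product)
20 | (2R,3R,4S)-2-[4-(benzyloxy)-3-methoxy-5-(4,4,5,5-tetramethyl-1,3,2-dioxaborolan-2-yl)phenyl]-4-{[4-(benzyloxy)-3-methoxyphenyl]methyl}-3-[(benzyloxy)methyl]oxolan-4-ol | COc1cc(C[C@@]2(O)CO[C@@H](c3cc(OC)c(OCc4ccccc4)c(B4OC(C)(C)C(C)(C)O4)c3)[C@H]2COCc2ccccc2)ccc1OCc1ccccc1 | intermediate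
21 | hexa-O-benzyl ether of 22 (benzyl on the four phenolic oxygens and on the CH2O groups at oxolane C3 and tetralin C2; full name in step 13) | COc1cc(C[C@@]2(O)CO[C@@H](c3cc(OC)c(OCc7ccccc7)c(-c4cc([C@H]5c6cc(OCc7ccccc7)c(OC)cc6C[C@@](O)(CO)[C@@H]5COCc5ccccc5)cc(OC)c4OCc4ccccc4)c3)[C@H]2COCc2ccccc2)ccc1OCc1ccccc1 | intermediate
22 | CNP0344108.1 (full name in step 14) | COc1cc(C[C@@]2(O)CO[C@@H](c3cc(OC)c(O)c(-c4cc([C@H]5c6cc(O)c(OC)cc6C[C@@](O)(CO)[C@@H]5CO)cc(OC)c4O)c3)[C@H]2CO)ccc1O | target

Total step count: 14
Longest linear sequence: 11 steps (steps 2, 3, 4, 5, 6, 7, 8, 10, 11, 13, 14)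

Steps most likely to fail

Step 5. The ester-deactivated, γ-substituted boronate is a weak and hindered partner, so turnover may be slow or discrimination between the aldehyde faces poor. Setting out from aldehyde 3 and boronate 8, the two would instead be heated without catalyst in toluene at 90 °C and the adduct lactonised with TsOH·H2O as before. The closed transition state still enforces the syn adduct, so the cis-lactone would form as a racemate, that is 10 together with its mirror image, the (4S,5S)-lactone F1. Preparative chromatography on an amylose tris(3,5-dimethylphenylcarbamate) chiral stationary phase would remove F1, and the route is rejoined at 10.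

Step 11. The β-hydroxy benzylic cation may fragment by C3–C4 cleavage (Grob-type, to an aryl ketone and a cinnamyl ether) or shed a benzyl group before the arene captures it. The bromine and the twisted benzyloxy group make the cation less stable, so longer exposure to the acid may be needed, which favours these pathways. Setting out from 18, the tertiary hydroxyl would be capped with triethylsilyl trifluoromethanesulfonate and 2,6-lutidine (CH2Cl2, −78 °C, the base preventing ionisation) to give the silyl ether F2. Its oxygen is much less able to push out the C3–C4 bond and no longer binds the Lewis acid. BF3·OEt2 in CH2Cl2 at −40 °C would then convert F2 into the silyloxy tetralin F3 by the same ring-opening Friedel–Crafts closure, and Bu4NF in THF at 0 °C would remove the silyl group, rejoining the route at 19.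

Step 13. Protodeboronation of the electron-rich ortho-benzyloxy boronate may outrun transmetalation onto the hindered arylpalladium bromide, giving reduced arene and not the biaryl. Setting out from bromide 18, stannylation with hexabutylditin and Pd(PPh3)4 in toluene at 110 °C would give the aryl stannane F4, which does not protodemetalate under neutral conditions. Stille coupling of F4 with bromide 19 (Pd(PPh3)4, CuI, CsF, DMF, 60 °C) would then give the biaryl, rejoining the route at 21.

Further compounds
F1 | step 5 | (4S,5S)-5-[4-(benzyloxy)-3-bromo-5-methoxyphenyl]-4-[(benzyloxy)methyl]-3-methylideneoxolan-2-one | C=C1C(=O)O[C@H](c2cc(OC)c(OCc3ccccc3)c(Br)c2)[C@@H]1COCc1ccccc1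
F2 | step 11 | (2R,3R,4S)-2-[4-(benzyloxy)-3-bromo-5-methoxyphenyl]-4-{[4-(benzyloxy)-3-methoxyphenyl]methyl}-3-[(benzyloxy)methyl]-4-[(triethylsilyl)oxy]oxolane | COc1cc(C[C@@]2(O[Si](CC)(CC)CC)CO[C@@H](c3cc(OC)c(OCc4ccccc4)c(Br)c3)[C@H]2COCc2ccccc2)ccc1OCc1ccccc1
F3 | step 11 | {(1S,2S,3S)-7-(benzyloxy)-1-[4-(benzyloxy)-3-bromo-5-methoxyphenyl]-2-[(benzyloxy)methyl]-6-methoxy-3-[(triethylsilyl)oxy]-1,2,3,4-tetrahydronaphthalen-3-yl}methanol | Brc1cc([C@H]2c3cc(OCc4ccccc4)c(OC)cc3C[C@@](O[Si](CC)(CC)CC)(CO)[C@@H]2COCc2ccccc2)cc(OC)c1OCc1ccccc1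
F4 | step 13 | (2R,3R,4S)-2-[4-(benzyloxy)-3-methoxy-5-(tributylstannyl)phenyl]-4-{[4-(benzyloxy)-3-methoxyphenyl]methyl}-3-[(benzyloxy)methyl]oxolan-4-ol | COc1cc(C[C@@]2(O)CO[C@@H](c3cc(OC)c(OCc4ccccc4)c([Sn](CCCC)(CCCC)CCCC)c3)[C@H]2COCc2ccccc2)ccc1OCc1ccccc1
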